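The data come from a simulation with made-up constants.

I could not read the flask at 15 h, because Friday's readings of it stop at 6.00 h.

- Friday's: starting material 20 mM; gas phase 11 mM (held); catalyst 0.40 mM; the very flask that is asked about, followed so far
- flask: starting material 20 mM; gas phase 11 mM (held); catalyst 0.40 mM; time 15 h

- Friday's (time / h: product / %, starting material / %): 0.833: 0, 99.4; 1.50: 0.7, 97.2; 2.50: 1.5, 94.9; 3.00: 2.1, 94.6; 4.00: 3.5, 91.6; 5.00: 5.2, 89.3; 6.00: 6.2, 86.0

(scatter of a reading: 0.5 percentage points)

- what was read earlier has a scatter of 0.5 percentage points, one standard deviation
- at the start none of the gas phase is in solution

- how much product there is at 15 h, in percent of the starting material charged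
- concentration of dissolved gas in solution at 15 h, in percent of saturation

So I folded the two times and Friday's last reading of starting material into one number, 0.377, the lifetime count. It is the time asked about over the time read, multiplied by the natural logarithm of charged over remaining starting material. In words, it says how many lifetimes of the starting material pass by then if the loss stays a pseudo-first-order decay at Friday's pace.

Read off that count, my estimate for the flask was 68.6% of its starting material kept and 31.4% lost. Friday's reading of product was 0.443 of the loss read at 6.00 h, so my reckoning gave 13.9% of product.

One number was not enough, though. That share had read 0.294 at 2.50 h, so within the scatter of 0.5 percentage points it seemed still to be moving, and I held my figure to be low. The count also says nothing of [dissolved gas], so I gave no figure for it.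

The forecast put product at 24% (18% to 30%), above my figure. It put [dissolved gas] at 93% of saturation (75% to 99%), reasoning that “the solution should sit at about 93% of saturation”.

The flask gave 18.3% of product and [dissolved gas] at 32.2% of saturation.

    2 starting material → homo dimer (k = 0.310 M⁻¹ h⁻¹)
    gas phase ⇌ dissolved gas, rate k2*(csat - [dissolved gas]) (kL = 0.0560 h⁻¹)
    starting material + dissolved gas + catalyst → catalyst + product (k = 72000 M⁻² h⁻¹)
    dissolved gas + catalyst ⇌ idle complex, settled at all times (K = 1300 M⁻¹)

At 15.0 h [dissolved gas] stood at 3.55 mM, and its half-life by the catalysed conversion alone, the other concentrations as charged, was 1.2 h, shorter than 15 h. The lifetime count's 68.6% stands against 68% of starting material in this flask. For the same flask read at 2.5 d, the count comes to 1.51 lifetimes, which reckons 22.1% left, and that flask held 22.5% of starting material.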